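**Retrosynthetic overview** (oxolane locants: O1, C2 aryl, C3 CH2O branch, C4 benzyl, C5 ring OCH2)
1. Target 18 is the p-coumarate of (−)-lariciresinol 16, the (2R,3S,4S)-oxolane; the last disconnection is the ester C–O bond at the C3 CH2O group (Mitsunobu), giving 16 and p-coumaric acid 17.
2. Enabling feature: C3 of the oxolane carries an exocyclic oxygenated carbon and sits between the O-bearing C2 and C4, and C5 is an unsubstituted O–CH2. At the aldehyde level this is a 3-formyloxolane, the retron of a Prins–pinacol rearrangement with C5 as a formaldehyde carbon.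
3. Key disconnection: C5–C4 (ring-closing Prins bond) together with C2–C3 (pinacol shift), giving the trans-4-aryl-5-[(E)-3-arylprop-1-enyl]-1,3-dioxolane 11; its old allylic carbinol carbon becomes the formyl carbon.
4. 11 comes from cross-metathesis of vinyl dioxolane 8 with eugenol pivalate 10; 8 comes from syn-alkoxyallylboration of vanillin pivalate 2 with allyl MOM ether 4 and MOM-to-methylene-acetal transfer (the MOM CH2 becomes C5).
5. Ring order: dioxolane (temporary), then oxane (transient, closed by C5–C4), then oxolane (by ring contraction). C2 comes from the allylboration, C4 from chirality transfer in the chair, C3 from equilibration.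

Key step: step 7

Assumption: the borane made from (−)-α-pinene, (+)-Ipc2BOMe, is taken to deliver the alkoxyallyl group to the Re face of the aryl aldehyde, as this reagent family does in allylborations of aromatic aldehydes; the antipodal borane would be used otherwise.

**Step 1**
Reactants: 1 vanillin (4-hydroxy-3-methoxybenzaldehyde)
Product: 2 4-formyl-2-methoxyphenyl 2,2-dimethylpropanoate
Conditions: PivCl, Et3N, DMAP (cat.), CH2Cl2, 0 °C to rt
Reagents that add atoms: pivaloyl chloride, CC(C)(C)C(=O)Cl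
Why: O-acylation of the phenol (nucleophilic acyl substitution), chosen because the pivalate makes this ring electron-poor for step 7 and should survive steps 3 to 8.

**Step 2**
Reactants: 3 prop-2-en-1-ol
Product: 4 3-(methoxymethoxy)prop-1-ene
Conditions: MOMCl, iPr2NEt, CH2Cl2, 0 °C to rt
Reagents that add atoms: chloromethyl methyl ether, COCCl
Why: MOM ether formation by O-alkylation, which brings in the OCH2O carbon that ends as the ring OCH2 carbon of the target.

**Step 3**
Reactants: 4 3-(methoxymethoxy)prop-1-ene; 2 4-formyl-2-methoxyphenyl 2,2-dimethylpropanoate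
Product: 7 4-[(1S,2S)-1-hydroxy-2-(methoxymethoxy)but-3-en-1-yl]-2-methoxyphenyl 2,2-dimethylpropanoate, via allyllithium 5 (not isolated), via allylborane 6 (not isolated)
Conditions: 4, s-BuLi, THF, −78 °C; (+)-Ipc2BOMe, −78 °C; BF3·OEt2, −78 °C; 2, −78 °C; then HOCH2CH2NH2, rt
Reagents that add atoms: none
Why: Brown alkoxyallylboration, in which the (Z)-γ-alkoxyallylborane adds through a closed chair transition state so that the Z geometry gives the syn 1,2-diol derivative and the isopinocampheyl groups select the aldehyde face, setting both carbinol centres as (1S,2S).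

**Step 4**
Reactants: 7 4-[(1S,2S)-1-hydroxy-2-(methoxymethoxy)but-3-en-1-yl]-2-methoxyphenyl 2,2-dimethylpropanoate
Product: 8 4-[(4S,5S)-5-ethenyl-1,3-dioxolan-4-yl]-2-methoxyphenyl 2,2-dimethylpropanoate
Conditions: BF3·OEt2 (0.2 equiv), CH2Cl2, 0 °C
Reagents that add atoms: none
Why: Lewis acid-catalysed intramolecular transacetalisation, in which the MOM group ionises and is captured by the neighbouring hydroxyl to give the methylene acetal with loss of methanol, both carbinol centres keeping their configuration (trans-4,5-disubstituted dioxolane).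

**Step 5**
Reactants: 9 eugenol (2-methoxy-4-(prop-2-en-1-yl)phenol)
Product: 10 2-methoxy-4-(prop-2-en-1-yl)phenyl 2,2-dimethylpropanoate
Conditions: PivCl, Et3N, DMAP (cat.), CH2Cl2, 0 °C to rt
Reagents that add atoms: pivaloyl chloride, CC(C)(C)C(=O)Cl
Why: phenol O-acylation, which lowers the nucleophilicity of this ring so that it should not intercept cations in step 7.

**Step 6**
Reactants: 8 4-[(4S,5S)-5-ethenyl-1,3-dioxolan-4-yl]-2-methoxyphenyl 2,2-dimethylpropanoate; 10 2-methoxy-4-(prop-2-en-1-yl)phenyl 2,2-dimethylpropanoate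
Product: 11 4-[(4S,5S)-5-[(1E)-3-{3-methoxy-4-[(2,2-dimethylpropanoyl)oxy]phenyl}prop-1-en-1-yl]-1,3-dioxolan-4-yl]-2-methoxyphenyl 2,2-dimethylpropanoate
Conditions: 10 (3 equiv), second-generation Hoveyda–Grubbs catalyst RuCl2(H2IMes)(=CH-C6H4-2-OiPr) (5 mol %), 1,4-benzoquinone (10 mol %), CH2Cl2, 40 °C
Reagents that add atoms: none
Why: olefin cross-metathesis of an allylarene with an allylically oxygenated terminal alkene, which should give mainly the E-alkene (benzoquinone suppresses isomerisation of the allylarene), the Z isomer being removed by chromatography because alkene geometry is translated into the C4 configuration in step 7.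

**Step 7**
Reactants: 11 4-[(4S,5S)-5-[(1E)-3-{3-methoxy-4-[(2,2-dimethylpropanoyl)oxy]phenyl}prop-1-en-1-yl]-1,3-dioxolan-4-yl]-2-methoxyphenyl 2,2-dimethylpropanoate
Product: 14 4-[(2R,3S,4S)-3-formyl-4-{[3-methoxy-4-(2,2-dimethylpropanoyloxy)phenyl]methyl}oxolan-2-yl]-2-methoxyphenyl 2,2-dimethylpropanoate, via oxocarbenium ion 12 (not isolated), via oxan-4-yl cation 13 (not isolated)
Conditions: SnCl4 (3 equiv), CH2Cl2, −78 to −20 °C; then aq. NaHCO3
Reagents that add atoms: none
Why: SnCl4 opens the methylene acetal at the allylic oxygen to the O-methylene oxocarbenium ion 12, whose CH2 carbon is attacked by the distal carbon of the E-alkene in a Prins cyclisation (6-endo-trig, chair transition state) that closes an oxane ring through the new bond between the O–CH2 carbon and the benzyl-bearing carbon; in cation 13 the aryl-bearing carbon then shifts from the tin-alkoxide carbon to the cationic carbon (pinacol shift), which contracts the oxane to the oxolane and unveils the formyl group. The closest known reaction type is the Prins–pinacol rearrangement of 4-alkenyl-1,3-dioxolanes to 3-acyltetrahydrofurans, which is also known to give 3-formyl products from secondary allylic carbinols. C2 keeps the configuration of the aryl carbinol because the migrating carbon shifts with retention, C4 is set in the chair, in which the aryl group and the benzyl group of the E-alkene are equatorial and the tin alkoxide is axial, so that aryl and benzyl end up trans on the oxolane, and C3 is set by the suprafacial shift, which leaves the formyl group cis to the aryl group (the C3 epimer of what the target needs, corrected in step 8). The step needs the productive mode of acetal opening, which is secured because the two modes interconvert and only the oxocarbenium ion on the benzylic oxygen has the alkene in reach; it needs the shift to win over chloride capture and hydride shift, which the alkoxide next to the cation and its axial position secure; and it needs C2 to hold, for which both phenols are pivalates, so that the electron-poor rings disfavour benzylic ionisation, a dissociative 2-oxonia-Cope/aldol course and Friedel–Crafts capture of the cation.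

**Step 8**
Reactants: 14 4-[(2R,3S,4S)-3-formyl-4-{[3-methoxy-4-(2,2-dimethylpropanoyloxy)phenyl]methyl}oxolan-2-yl]-2-methoxyphenyl 2,2-dimethylpropanoate
Product: 15 4-[(2R,3R,4S)-3-formyl-4-{[3-methoxy-4-(2,2-dimethylpropanoyloxy)phenyl]methyl}oxolan-2-yl]-2-methoxyphenyl 2,2-dimethylpropanoate
Conditions: DBU (0.3 equiv), CH2Cl2, rt
Reagents that add atoms: none
Why: base-mediated epimerisation of the aldehyde α-centre through its enolate (thermodynamic control), in which the formyl group should prefer the side away from the ring-bound aryl group at C2, a larger cis neighbour than the CH2Ar group at C4, so that 15 (2,3-trans, 3,4-cis) should predominate while C2 and C4 stay untouched and unchanged 14 is separated and resubjected.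

**Step 9**
Reactants: 15 4-[(2R,3R,4S)-3-formyl-4-{[3-methoxy-4-(2,2-dimethylpropanoyloxy)phenyl]methyl}oxolan-2-yl]-2-methoxyphenyl 2,2-dimethylpropanoate
Product: 16 (−)-lariciresinol, 4-[(2R,3S,4S)-4-[(4-hydroxy-3-methoxyphenyl)methyl]-3-(hydroxymethyl)oxolan-2-yl]-2-methoxyphenol
Conditions: LiAlH4, THF, −78 °C to rt; aq. potassium sodium tartrate
Reagents that add atoms: none
Why: hydride reduction of the aldehyde to the primary alcohol and reductive cleavage of both aryl pivalates in one operation, the addition at −78 °C reducing the aldehyde before it can epimerise and no stereocentre being touched.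

**Step 10**
Reactants: 16 (−)-lariciresinol; 17 p-coumaric acid, (2E)-3-(4-hydroxyphenyl)prop-2-enoic acid
Product: 18 lariciresinol p-coumarate, [(2R,3S,4S)-2-(4-hydroxy-3-methoxyphenyl)-4-[(4-hydroxy-3-methoxyphenyl)methyl]oxolan-3-yl]methyl (2E)-3-(4-hydroxyphenyl)prop-2-enoate
Conditions: PPh3, DIAD, THF, 0 °C to rt
Reagents that add atoms: none
Why: Mitsunobu esterification, expected to be chemoselective without phenol protection because only the carboxylic acid is acidic enough to protonate the betaine and serve as nucleophile while the single aliphatic primary hydroxyl is the one activated at phosphorus, the carbinol carbon being no stereocentre and the E-alkene untouched.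

**Compound list**
1 | vanillin (4-hydroxy-3-methoxybenzaldehyde) | COc1cc(C=O)ccc1O | starting material
2 | 4-formyl-2-methoxyphenyl 2,2-dimethylpropanoate | COc1cc(C=O)ccc1OC(=O)C(C)(C)C | intermediate
3 | prop-2-en-1-ol | C=CCO | starting material
4 | 3-(methoxymethoxy)prop-1-ene | C=CCOCOC | intermediate
5 | [(2Z)-3-(methoxymethoxy)prop-2-en-1-yl]lithium | [Li]C/C=C\OCOC | intermediate
6 | [(2Z)-3-(methoxymethoxy)prop-2-en-1-yl]bis[(1S,2R,3S,5S)-2,6,6-trimethylbicyclo[3.1.1]heptan-3-yl]borane | COCO/C=C\CB([C@H]1C[C@H]2C[C@@H]([C@@H]1C)C2(C)C)[C@H]1C[C@H]2C[C@@H]([C@@H]1C)C2(C)C | intermediate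
7 | 4-[(1S,2S)-1-hydroxy-2-(methoxymethoxy)but-3-en-1-yl]-2-methoxyphenyl 2,2-dimethylpropanoate | C=C[C@H](OCOC)[C@@H](O)c1ccc(OC(=O)C(C)(C)C)c(OC)c1 | intermediate
8 | 4-[(4S,5S)-5-ethenyl-1,3-dioxolan-4-yl]-2-methoxyphenyl 2,2-dimethylpropanoate | C=C[C@@H]1OCO[C@H]1c2ccc(OC(=O)C(C)(C)C)c(OC)c2 | intermediate
9 | eugenol (2-methoxy-4-(prop-2-en-1-yl)phenol) | COc1cc(CC=C)ccc1O | starting material
10 | 2-methoxy-4-(prop-2-en-1-yl)phenyl 2,2-dimethylpropanoate | COc1cc(CC=C)ccc1OC(=O)C(C)(C)C | intermediate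
11 | 4-[(4S,5S)-5-[(1E)-3-{3-methoxy-4-[(2,2-dimethylpropanoyl)oxy]phenyl}prop-1-en-1-yl]-1,3-dioxolan-4-yl]-2-methoxyphenyl 2,2-dimethylpropanoate | COc1cc(C/C=C/[C@@H]2OCO[C@H]2c3ccc(OC(=O)C(C)(C)C)c(OC)c3)ccc1OC(=O)C(C)(C)C | intermediate
12 | ring-opened form of 11: CH2=O+ on the benzylic oxygen, Cl4Sn–O on the allylic carbon, both carbinol configurations as in 11, E-alkene (zwitterion) | C=[O+][C@@H](c1ccc(OC(=O)C(C)(C)C)c(OC)c1)[C@@H](O[Sn-](Cl)(Cl)(Cl)Cl)/C=C/Cc1ccc(OC(=O)C(C)(C)C)c(OC)c1 | intermediate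
13 | oxan-4-yl cation: 2-aryl, 3-(Cl4Sn–O), 5-(arylmethyl), 2,3-cis and 2,5-trans, cationic C4 (zwitterion) | COc1cc(C[C@@H]2CO[C@@H](c3ccc(OC(=O)C(C)(C)C)c(OC)c3)[C@@H](O[Sn-](Cl)(Cl)(Cl)Cl)[CH+]2)ccc1OC(=O)C(C)(C)C | intermediate
14 | 4-[(2R,3S,4S)-3-formyl-4-{[3-methoxy-4-(2,2-dimethylpropanoyloxy)phenyl]methyl}oxolan-2-yl]-2-methoxyphenyl 2,2-dimethylpropanoate (formyl cis to C2 aryl, trans to C4 benzyl) | COc1cc(C[C@@H]2CO[C@@H](c3ccc(OC(=O)C(C)(C)C)c(OC)c3)[C@H]2C=O)ccc1OC(=O)C(C)(C)C | intermediate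
15 | 4-[(2R,3R,4S)-3-formyl-4-{[3-methoxy-4-(2,2-dimethylpropanoyloxy)phenyl]methyl}oxolan-2-yl]-2-methoxyphenyl 2,2-dimethylpropanoate (formyl trans to C2 aryl, cis to C4 benzyl) | COc1cc(C[C@@H]2CO[C@@H](c3ccc(OC(=O)C(C)(C)C)c(OC)c3)[C@@H]2C=O)ccc1OC(=O)C(C)(C)C | intermediate
16 | (−)-lariciresinol, 4-[(2R,3S,4S)-4-[(4-hydroxy-3-methoxyphenyl)methyl]-3-(hydroxymethyl)oxolan-2-yl]-2-methoxyphenol | COc1cc(C[C@@H]2CO[C@@H](c3ccc(O)c(OC)c3)[C@@H]2CO)ccc1O | intermediate
17 | p-coumaric acid, (2E)-3-(4-hydroxyphenyl)prop-2-enoic acid | OC(=O)/C=C/c1ccc(O)cc1 | starting material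
18 | lariciresinol p-coumarate, [(2R,3S,4S)-2-(4-hydroxy-3-methoxyphenyl)-4-[(4-hydroxy-3-methoxyphenyl)methyl]oxolan-3-yl]methyl (2E)-3-(4-hydroxyphenyl)prop-2-enoate | COc1cc(C[C@@H]2CO[C@@H](c3ccc(O)c(OC)c3)[C@@H]2COC(=O)/C=C/c2ccc(O)cc2)ccc1O | target

**Step count and risks**
Total steps: 10. Longest linear sequence: 8 steps (steps 1, 3, 4, 6, 7, 8, 9, 10, from vanillin).

Step 7. The stereochemical link between C2 and C4 may be lost if the cascade runs through a dissociated 2-oxonia-Cope/aldol course or the aryl carbinol ionises. The unsubstituted acetal may also ionise too slowly, so that chloride capture or allylic C–O heterolysis takes over. The fallback sets out from 2 and comes back at 16; it sets C2 and C3 by propargylation and C4 by hydrogenation.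
- Marshall propargylation of 2 with the allenylzinc reagent made from (2R)-2-(methanesulfonyloxy)but-3-yn-1-yl 2,2-dimethylpropanoate (Pd(OAc)2, PPh3, Et2Zn, THF, −20 °C) should give the anti homopropargylic alcohol (2S,3R)-2-ethynyl-3-hydroxy-3-[3-methoxy-4-(2,2-dimethylpropanoyloxy)phenyl]propyl 2,2-dimethylpropanoate F1. The (2R) configuration assumes the usual anti SN2′ palladation and syn SE2′ addition.
- Sonogashira coupling of F1 (PdCl2(PPh3)2, CuI, Et3N) with 4-iodo-2-methoxyphenyl 2,2-dimethylpropanoate F2, made from commercial 4-iodo-2-methoxyphenol and pivaloyl chloride, gives the aryl alkyne 4-[(3S,4R)-4-hydroxy-4-[3-methoxy-4-(2,2-dimethylpropanoyloxy)phenyl]-3-[(2,2-dimethylpropanoyloxy)methyl]but-1-yn-1-yl]-2-methoxyphenyl 2,2-dimethylpropanoate F3.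
- Alkyne Prins cyclisation of F3 with paraformaldehyde and TMSOTf (CH2Cl2, −78 to 0 °C; 5-exo-dig capture of the oxocarbenium ion, triflate trapping of the aryl-stabilised vinyl cation) should give the exocyclic vinyl triflate 4-[(E)-{(4S,5R)-5-[3-methoxy-4-(2,2-dimethylpropanoyloxy)phenyl]-4-[(2,2-dimethylpropanoyloxy)methyl]oxolan-3-ylidene}(trifluoromethanesulfonyloxy)methyl]-2-methoxyphenyl 2,2-dimethylpropanoate F4.
- Hydrogenation of F4 (H2, PtO2, Et3N, EtOAc) removes the triflate and should saturate the alkene from the face opposite the C3 substituent, giving the 3,4-cis compound [(2R,3S,4S)-2-[3-methoxy-4-(2,2-dimethylpropanoyloxy)phenyl]-4-{[3-methoxy-4-(2,2-dimethylpropanoyloxy)phenyl]methyl}oxolan-3-yl]methyl 2,2-dimethylpropanoate F5.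
- LiAlH4 (THF) cleaves the three pivalates of F5 and returns to 16.

Step 8. The equilibrium may not favour the wanted epimer enough, or the β-alkoxy aldehyde may open by elimination under base and scramble C2. The fallback sets out from 14 and comes back at 15; it uses kinetic instead of thermodynamic control.
- 14 is converted (TMSOTf, Et3N, CH2Cl2, 0 °C) into its trimethylsilyl enol ether, the 3-[(trimethylsilyloxy)methylidene]oxolane with C2 and C4 as in 14 (E isomer drawn, either isomer serves) F6.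
- Protonation of F6 at −78 °C (TBAF, AcOH, THF) delivers the proton to the less hindered face. In the case where equilibration fails, that is the face syn to the aryl group, so the formyl group is placed on the benzyl side and 15 results.

Step 10. The phenols may compete as nucleophiles or consume the betaine, giving aryl ethers or poor conversion. The fallback sets out from 16 and 17 and comes back at 18.
- Persilylation of 16 (TBSCl, imidazole, DMF) gives (2R,3S,4S)-2-{4-[(tert-butyldimethylsilyl)oxy]-3-methoxyphenyl}-4-({4-[(tert-butyldimethylsilyl)oxy]-3-methoxyphenyl}methyl)-3-{[(tert-butyldimethylsilyl)oxy]methyl}oxolane F7.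
- Mild acid (PPTS, MeOH, rt) cleaves only the primary alkyl silyl ether and gives [(2R,3S,4S)-2-{4-[(tert-butyldimethylsilyl)oxy]-3-methoxyphenyl}-4-({4-[(tert-butyldimethylsilyl)oxy]-3-methoxyphenyl}methyl)oxolan-3-yl]methanol F8.
- 17 is silylated twice (TBSCl, imidazole, DMF) to tert-butyldimethylsilyl (2E)-3-{4-[(tert-butyldimethylsilyl)oxy]phenyl}prop-2-enoate F9, whose silyl ester is hydrolysed (AcOH, THF–H2O) to (2E)-3-{4-[(tert-butyldimethylsilyl)oxy]phenyl}prop-2-enoic acid F10.
- Carbodiimide coupling of F8 and F10 (EDC·HCl, DMAP, CH2Cl2) gives the tris(tert-butyldimethylsilyl) ether of 18 F11.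
- Buffered fluoride (TBAF, AcOH, THF, 0 °C) removes the three aryl silyl ethers from F11 and gives 18.

**Further compounds**
F1 | step 7 | (2S,3R)-2-ethynyl-3-hydroxy-3-[3-methoxy-4-(2,2-dimethylpropanoyloxy)phenyl]propyl 2,2-dimethylpropanoate | C#C[C@@H](COC(=O)C(C)(C)C)[C@@H](O)c1ccc(OC(=O)C(C)(C)C)c(OC)c1
F2 | step 7 | 4-iodo-2-methoxyphenyl 2,2-dimethylpropanoate | COc1cc(I)ccc1OC(=O)C(C)(C)C
F3 | step 7 | 4-[(3S,4R)-4-hydroxy-4-[3-methoxy-4-(2,2-dimethylpropanoyloxy)phenyl]-3-[(2,2-dimethylpropanoyloxy)methyl]but-1-yn-1-yl]-2-methoxyphenyl 2,2-dimethylpropanoate | COc1cc(C#C[C@@H](COC(=O)C(C)(C)C)[C@@H](O)c2ccc(OC(=O)C(C)(C)C)c(OC)c2)ccc1OC(=O)C(C)(C)C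
F4 | step 7 | 4-[(E)-{(4S,5R)-5-[3-methoxy-4-(2,2-dimethylpropanoyloxy)phenyl]-4-[(2,2-dimethylpropanoyloxy)methyl]oxolan-3-ylidene}(trifluoromethanesulfonyloxy)methyl]-2-methoxyphenyl 2,2-dimethylpropanoate | COc1cc(/C(OS(=O)(=O)C(F)(F)F)=C2\CO[C@@H](c3ccc(OC(=O)C(C)(C)C)c(OC)c3)[C@@H]2COC(=O)C(C)(C)C)ccc1OC(=O)C(C)(C)C
F5 | step 7 | [(2R,3S,4S)-2-[3-methoxy-4-(2,2-dimethylpropanoyloxy)phenyl]-4-{[3-methoxy-4-(2,2-dimethylpropanoyloxy)phenyl]methyl}oxolan-3-yl]methyl 2,2-dimethylpropanoate | COc1cc(C[C@@H]2CO[C@@H](c3ccc(OC(=O)C(C)(C)C)c(OC)c3)[C@@H]2COC(=O)C(C)(C)C)ccc1OC(=O)C(C)(C)C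
F6 | step 8 | trimethylsilyl enol ether of 14, 3-[(E)-(trimethylsilyloxy)methylidene]oxolane with C2 and C4 as in 14 | COc1cc(C[C@@H]2CO[C@@H](c3ccc(OC(=O)C(C)(C)C)c(OC)c3)/C2=C/O[Si](C)(C)C)ccc1OC(=O)C(C)(C)C
F7 | step 10 | (2R,3S,4S)-2-{4-[(tert-butyldimethylsilyl)oxy]-3-methoxyphenyl}-4-({4-[(tert-butyldimethylsilyl)oxy]-3-methoxyphenyl}methyl)-3-{[(tert-butyldimethylsilyl)oxy]methyl}oxolane | COc1cc(C[C@@H]2CO[C@@H](c3ccc(O[Si](C)(C)C(C)(C)C)c(OC)c3)[C@@H]2CO[Si](C)(C)C(C)(C)C)ccc1O[Si](C)(C)C(C)(C)C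
F8 | step 10 | [(2R,3S,4S)-2-{4-[(tert-butyldimethylsilyl)oxy]-3-methoxyphenyl}-4-({4-[(tert-butyldimethylsilyl)oxy]-3-methoxyphenyl}methyl)oxolan-3-yl]methanol | COc1cc(C[C@@H]2CO[C@@H](c3ccc(O[Si](C)(C)C(C)(C)C)c(OC)c3)[C@@H]2CO)ccc1O[Si](C)(C)C(C)(C)C
F9 | step 10 | tert-butyldimethylsilyl (2E)-3-{4-[(tert-butyldimethylsilyl)oxy]phenyl}prop-2-enoate | CC(C)(C)[Si](C)(C)OC(=O)/C=C/c1ccc(O[Si](C)(C)C(C)(C)C)cc1
F10 | step 10 | (2E)-3-{4-[(tert-butyldimethylsilyl)oxy]phenyl}prop-2-enoic acid | OC(=O)/C=C/c1ccc(O[Si](C)(C)C(C)(C)C)cc1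
F11 | step 10 | tris(tert-butyldimethylsilyl) ether of 18, [(2R,3S,4S)-2-{4-[(tert-butyldimethylsilyl)oxy]-3-methoxyphenyl}-4-({4-[(tert-butyldimethylsilyl)oxy]-3-methoxyphenyl}methyl)oxolan-3-yl]methyl (2E)-3-{4-[(tert-butyldimethylsilyl)oxy]phenyl}prop-2-enoate | COc1cc(C[C@@H]2CO[C@@H](c3ccc(O[Si](C)(C)C(C)(C)C)c(OC)c3)[C@@H]2COC(=O)/C=C/c2ccc(O[Si](C)(C)C(C)(C)C)cc2)ccc1O[Si](C)(C)C(C)(C)C
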